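## Retrosynthetic overview

1. The spiro-dihydropyran is cut by a retro-oxa-Diels–Alder step (O–C11 and C13–CH2) into (+)-alantolactone and ent-β-elemenal, which are joined in the last step.
2. In alantolactone the α-methylene group is put on last and C4 is set by hydrogenation of the ring-A alkene; rings A and B are closed together by an intramolecular Diels–Alder reaction of a vinylallene lactone that forms C1–C2 and C5–C10.
3. Enabling feature: in ring A (C1, C2, C3, C4, C5, C10) the fusion carbon C5 carries the C5=C6 double bond of ring B. Ring A is therefore the [4+2] adduct of the diene C2=C3–C4=C5 of an allene C4=C5=C6 with the C1=C10 alkene, and C6–C7–C8–C9 of ring B, held by the cis-lactone, is the tether.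
4. The vinylallene lactone comes from an anti cross-aldol of but-2-ynal with methyl 4-oxobutanoate, a reagent-controlled methallylation, an anti-SN2′ opening of the propargylic lactone by a vinylcopper reagent (centre to axis) and relactonisation at the C8 oxygen.
5. ent-β-Elemenal comes from (S)-carvone (chiral-imine Michael addition for the quaternary centre, decarboxylation to vinyl, ketone to isopropenyl, allylic oxidation). Ring order: lactone, then rings A and B in one step; the elemane ring is taken from the chiral pool; the dihydropyran is formed last.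

Key step: step 6

Remark: the elemane half of the given structure belongs to the antipodal (ent) β-elemene series, so (S)-(+)-carvone is the chiral source. Eudesmane numbering (C1 to C15) is used for the lactone half and primed locants for the cyclohexane of the elemane half (C1′ quaternary, C2′ and C4′ substituted).

## Route

Step 1
Reactants: 1 but-2-yn-1-ol
Product: 2 but-2-ynal
Conditions: MnO2 (activated, excess), CH2Cl2, rt; filtered solution used directly
Reagents that add atoms: none
Why: Activated MnO2 oxidises propargylic alcohols selectively to ynals (heterogeneous allylic/propargylic oxidation), and the volatile aldehyde is best used as its solution.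

Step 2
Reactants: 2 but-2-ynal; 3 methyl 4-oxobutanoate
Product: 5 (2R,3S)-5-oxo-2-(prop-1-yn-1-yl)oxolane-3-carbaldehyde, via aldol adduct 4 (not isolated)
Conditions: 2 (1.5 equiv), 3 (added slowly), (S)-α,α-bis[3,5-bis(trifluoromethyl)phenyl]pyrrolidin-2-ylmethanol (10 mol %), dioxane, rt; then camphorsulfonic acid (cat.), CH2Cl2, rt
Reagents that add atoms: none
Why: Enamine-mediated direct cross-aldol reaction in which the diarylprolinol condenses only with the enolisable aldehyde 3 and its (E)-enamine adds to the non-enolisable ynal through a hydrogen-bond-organised transition state, which should set the anti pair (3S,4R) of 4, after which acid closes the propargylic hydroxyl onto the methyl ester to give the cis γ-lactone.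

Step 3
Reactants: 5 (2R,3S)-5-oxo-2-(prop-1-yn-1-yl)oxolane-3-carbaldehyde
Product: 6 (4R,5R)-4-[(1R)-1-hydroxy-3-methylbut-3-en-1-yl]-5-(prop-1-yn-1-yl)oxolan-2-one
Conditions: (+)-Ipc2BOMe, CH2=C(CH3)CH2MgCl, Et2O, −78 °C to rt, then 5, −78 °C; then pH 7 buffer, H2O2, MeOH, 0 °C
Reagents that add atoms: 2-methylallylmagnesium chloride, CC(=C)C[Mg]Cl
Why: Brown allylboration through a closed chair transition state in which the isopinocampheyl groups of the borane made from (+)-Ipc2BOMe direct the methallyl group to the Re face of the aldehyde, so that reagent control should set the (R) carbinol centre C8 against the weak Felkin bias of the ring.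

Step 4
Reactants: 6 (4R,5R)-4-[(1R)-1-hydroxy-3-methylbut-3-en-1-yl]-5-(prop-1-yn-1-yl)oxolan-2-one
Product: 7 (4S,5R)-4-[(1R)-3-methyl-1-(triethylsilyloxy)but-3-en-1-yl]-5-(prop-1-yn-1-yl)oxolan-2-one
Conditions: Et3SiCl, imidazole, DMAP (cat.), CH2Cl2, 0 °C
Reagents that add atoms: chlorotriethylsilane, CC[Si](Cl)(CC)CC
Why: Standard silylation of a secondary alcohol, needed so that the C8 alkoxide cannot transacylate the neighbouring lactone under the basic conditions of the next step.

Step 5
Reactants: 7 (4S,5R)-4-[(1R)-3-methyl-1-(triethylsilyloxy)but-3-en-1-yl]-5-(prop-1-yn-1-yl)oxolan-2-one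
Product: 10 (4S,5R)-4-[(aS)-3-methylpenta-1,2,4-trien-1-yl]-5-(2-methylprop-2-en-1-yl)oxolan-2-one, via silyl allenyl acid 8 (not isolated), via allenyl hydroxy acid 9 (not isolated)
Conditions: CH2=CHMgBr (3 equiv), CuBr·SMe2 (1.5 equiv), THF, −78 to −30 °C; then AcOH (aq); then Bu4NF, AcOH, THF, rt; then citric acid (aq) to pH 3
Reagents that add atoms: vinylmagnesium bromide, C=C[Mg]Br
Why: Anti-selective SN2′ substitution of a propargylic carboxylate by an organocopper reagent with the lactone C6–O bond as leaving group: vinyl enters at the methyl-bearing alkyne carbon anti to that bond, so the (R) centre C6 should become the (aS) allene axis, and after fluoride cleavage of the silyl ether the freed 4-hydroxy acid closes to the cis γ-lactone with retention at C8.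

Step 6
Reactants: 10 (4S,5R)-4-[(aS)-3-methylpenta-1,2,4-trien-1-yl]-5-(2-methylprop-2-en-1-yl)oxolan-2-one
Product: 11 (3aS,8aR,9aR)-5,8a-dimethyl-3a,7,8,8a,9,9a-hexahydronaphtho[2,3-b]furan-2(3H)-one
Conditions: toluene (0.01 M), BHT (cat.), 110 °C, sealed tube
Reagents that add atoms: none
Why: Thermal intramolecular Diels–Alder reaction (type 1, fused mode), concerted and asynchronous: the vinylallene unit C2=C3–C4=C5 is the diene, the unactivated C10=C1 isopropenyl alkene is the dienophile, and the outer allene bond C5=C6 is carried through untouched as the ring-B alkene of the target. The closest known reaction type is the intramolecular cycloaddition of vinylallenes to unactivated alkenes, including transfer of chirality from the allene axis to carbon. Ring A is closed by the [4+2] event itself (C1–C2 and C5–C10 both lie in it), and ring B is closed at the same time through C5–C10 as the six-membered tether ring (C6–C7–C8–C9), cis-fused to the lactone already in place. The only new stereocentre is C10: the tether carbon C7 sits on one π face of the diene, so the dienophile can reach only that face, and the tether forces C9 outward and the C10 methyl over the diene, so the (aS) axis should give (R)-C10 with the methyl cis to the lactone. The step needs fused and not bridged regiochemistry and no competing dienophile or hydrogen shift: the four-atom tether secures the first, the lactone still lacks its α-methylene group, and the vinyl terminus carries no allylic hydrogen for a [1,5] shift.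

Step 7
Reactants: 11 (3aS,8aR,9aR)-5,8a-dimethyl-3a,7,8,8a,9,9a-hexahydronaphtho[2,3-b]furan-2(3H)-one
Product: 12 (3aS,5S,8aR,9aR)-5,8a-dimethyl-3a,5,6,7,8,8a,9,9a-octahydronaphtho[2,3-b]furan-2(3H)-one
Conditions: H2 (4 atm), RhCl(PPh3)3 (10 mol %), benzene, 40 °C, stopped after one equivalent of H2
Reagents that add atoms: none
Why: Homogeneous hydrogenation with RhCl(PPh3)3 discriminates alkenes by steric access and adds 1,2: the ring-A bond C3=C4 is open whereas C5=C6 is flanked by the quaternary C10 and by C7, and hydrogen should be delivered to the α face opposite the axial C10 methyl, which gives the 4β-methyl (4S) centre.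

Step 8
Reactants: 12 (3aS,5S,8aR,9aR)-5,8a-dimethyl-3a,5,6,7,8,8a,9,9a-octahydronaphtho[2,3-b]furan-2(3H)-one
Product: 15 (+)-alantolactone, via Mannich base 13 (not isolated), via ammonium iodide 14 (not isolated)
Conditions: LiN(i-Pr)2, THF, −78 °C; CH2=N(CH3)2 iodide, −78 °C to rt; then CH3I, MeOH, rt; then NaHCO3 (aq), CH2Cl2, rt
Reagents that add atoms: N,N-dimethylmethyleneiminium iodide (Eschenmoser's salt), C=[N+](C)C.[I-]
Why: Eschenmoser methylenation (aminomethylation of the lactone enolate, quaternisation, base-induced elimination) is the standard route to an α-methylene-γ-butyrolactone, and C11 becomes trigonal so no stereocentre is at stake.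

Step 9
Reactants: 16 (S)-(+)-carvone
Product: 17 (5S)-2-methyl-5-(prop-1-en-2-yl)cyclohexan-1-one (dihydrocarvone, mixture at C2)
Conditions: LiBH(s-Bu)3, THF, −78 °C; then H2O
Reagents that add atoms: none
Why: Conjugate hydride reduction of a β-unsubstituted cyclohexenone by a bulky trialkylborohydride leaves the isopropenyl group untouched, and the configuration at C2 is irrelevant because this carbon becomes trigonal in the next step.

Step 10
Reactants: 17 (5S)-2-methyl-5-(prop-1-en-2-yl)cyclohexan-1-one
Product: 20 methyl 3-[(1R,4S)-1-methyl-2-oxo-4-(prop-1-en-2-yl)cyclohexyl]propanoate, via chiral imine 18 (not isolated), via adduct imine 19 (not isolated)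
Conditions: (S)-1-phenylethylamine, p-TsOH (cat.), toluene, reflux (Dean–Stark); then methyl acrylate, hydroquinone (cat.), THF, 50 °C; then AcOH (20 % aq), rt
Reagents that add atoms: methyl acrylate, C=CC(=O)OC
Why: Asymmetric Michael addition of a chiral imine through its more substituted secondary enamine tautomer (d'Angelo reaction): the acrylate is taken up in an aza-ene-like transition state on the enamine face anti to the phenyl group of the (S)-amine, which is the face trans to the isopropenyl group, so the quaternary centre should form with (R) configuration against the intrinsic axial preference.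

Step 11
Reactants: 20 methyl 3-[(1R,4S)-1-methyl-2-oxo-4-(prop-1-en-2-yl)cyclohexyl]propanoate
Product: 21 3-[(1R,4S)-1-methyl-2-oxo-4-(prop-1-en-2-yl)cyclohexyl]propanoic acid
Conditions: LiOH, THF/H2O, rt; then HCl (1 M)
Reagents that add atoms: lithium hydroxide, [Li+].[OH-]
Why: Plain saponification of a methyl ester, to which the ketone, the quaternary centre and the alkene are inert.

Step 12
Reactants: 21 3-[(1R,4S)-1-methyl-2-oxo-4-(prop-1-en-2-yl)cyclohexyl]propanoic acid
Product: 22 (2R,5S)-2-ethenyl-2-methyl-5-(prop-1-en-2-yl)cyclohexan-1-one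
Conditions: Pb(OAc)4 (1.5 equiv), Cu(OAc)2 (cat.), pyridine, benzene, 80 °C
Reagents that add atoms: none
Why: Kochi oxidative decarboxylation: Pb(OAc)4 generates the primary alkyl radical with loss of CO2 and Cu(OAc)2 oxidises it to the terminal alkene, which turns the propanoic acid chain into the vinyl group without touching the quaternary centre.

Step 13
Reactants: 22 (2R,5S)-2-ethenyl-2-methyl-5-(prop-1-en-2-yl)cyclohexan-1-one
Product: 23 (2R,5S)-2-ethenyl-2-methyl-5-(prop-1-en-2-yl)cyclohexane-1-carbonitrile (mixture at C1)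
Conditions: TosMIC, t-BuOK, EtOH (1.5 equiv), DME, 0 to 40 °C
Reagents that add atoms: p-toluenesulfonylmethyl isocyanide (TosMIC), Cc1ccc(cc1)S(=O)(=O)C[N+]#[C-]
Why: Van Leusen reductive cyanation converts a hindered ketone directly into the homologous nitrile, and the new centre, formed as a mixture, is corrected in the next step.

Step 14
Reactants: 23 (2R,5S)-2-ethenyl-2-methyl-5-(prop-1-en-2-yl)cyclohexane-1-carbonitrile
Product: 26 1-[(1S,2R,5S)-2-ethenyl-2-methyl-5-(prop-1-en-2-yl)cyclohexyl]ethan-1-one, via lithium ketimide 24 (not isolated), via ketone epimers 25 (not isolated)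
Conditions: CH3Li, Et2O, 0 °C to rt; then HCl (1 M), THF, rt; then NaOMe (cat.), MeOH, rt
Reagents that add atoms: methyllithium, [Li]C; water, O
Why: Addition of an organolithium to a nitrile and hydrolysis of the ketimine give the methyl ketone, and base equilibration should place the acetyl group equatorial, trans to the vinyl group and cis to the C4′ substituent (thermodynamic control in the chair with the C4′ isopropenyl group equatorial).

Step 15
Reactants: 26 1-[(1S,2R,5S)-2-ethenyl-2-methyl-5-(prop-1-en-2-yl)cyclohexyl]ethan-1-one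
Product: 27 (1R,2R,4S)-1-ethenyl-1-methyl-2,4-di(prop-1-en-2-yl)cyclohexane (ent-β-elemene)
Conditions: Ph3PCH3Br, t-BuOK, THF, 0 °C to reflux
Reagents that add atoms: methyltriphenylphosphonium bromide, C[P+](c1ccccc1)(c1ccccc1)c1ccccc1.[Br-]
Why: Wittig methylenation of a methyl ketone whose α-centre already has its thermodynamic configuration, so the basic ylide cannot scramble it.

Step 16
Reactants: 27 (1R,2R,4S)-1-ethenyl-1-methyl-2,4-di(prop-1-en-2-yl)cyclohexane
Product: 28 (1R,2R,4S)-4-(3-chloroprop-1-en-2-yl)-1-ethenyl-1-methyl-2-(prop-1-en-2-yl)cyclohexane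
Conditions: Ca(OCl)2, CO2 (solid), CH2Cl2/H2O, 0 °C
Reagents that add atoms: calcium hypochlorite, [Ca+2].[O-]Cl.[O-]Cl
Why: Ene-type allylic chlorination by HOCl puts chlorine on the terminal carbon of a 1,1-disubstituted alkene with shift of the double bond; the C4′ isopropenyl group should react faster than the C2′ one, which is shielded by the neighbouring quaternary carbon, and the vinyl group has no allylic hydrogen.

Step 17
Reactants: 28 (1R,2R,4S)-4-(3-chloroprop-1-en-2-yl)-1-ethenyl-1-methyl-2-(prop-1-en-2-yl)cyclohexane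
Product: 29 2-[(1S,3R,4R)-4-ethenyl-4-methyl-3-(prop-1-en-2-yl)cyclohexyl]prop-2-enal (ent-β-elemenal)
Conditions: 4-methylmorpholine N-oxide (4 equiv), KI (cat.), NaHCO3, MeCN, 40 °C
Reagents that add atoms: 4-methylmorpholine N-oxide, C[N+]1([O-])CCOCC1
Why: Amine N-oxide oxidation of an allylic halide (Kornblum-type: O-alkylation, then base-induced loss of the amine) gives the 2-substituted acrolein directly without over-oxidation.

Step 18
Reactants: 15 (+)-alantolactone; 29 2-[(1S,3R,4R)-4-ethenyl-4-methyl-3-(prop-1-en-2-yl)cyclohexyl]prop-2-enal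
Product: 30 CNP0175206.1 (spiro-dihydropyran adduct)
Conditions: neat, 15 (1.5 equiv), BHT (cat.), 120 °C, sealed tube
Reagents that add atoms: none
Why: Thermal oxa-Diels–Alder reaction of a 2-substituted acrolein (1-oxadiene) with the acrylate-type alkene of the α-methylene lactone, the mode in which acrolein combines with methacrylate-type alkenes (oxygen to the carbonyl-bearing carbon, carbon to CH2); the oxadiene should approach the exocyclic alkene from the convex face of the cis-fused lactone (the face of H7 and H8), which sets the spiro centre.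

## Compound list

1 | but-2-yn-1-ol | CC#CCO | starting material
2 | but-2-ynal | CC#CC=O | intermediate
3 | methyl 4-oxobutanoate | COC(=O)CCC=O | starting material
4 | methyl (3S,4R)-3-formyl-4-hydroxyhept-5-ynoate (anti aldol adduct) | COC(=O)C[C@H](C=O)[C@@H](O)C#CC | intermediate
5 | (2R,3S)-5-oxo-2-(prop-1-yn-1-yl)oxolane-3-carbaldehyde (cis) | O=C[C@H]1CC(=O)O[C@H]1C#CC | intermediate
6 | (4R,5R)-4-[(1R)-1-hydroxy-3-methylbut-3-en-1-yl]-5-(prop-1-yn-1-yl)oxolan-2-one | C=C(C)C[C@@H](O)[C@H]1CC(=O)O[C@H]1C#CC | intermediate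
7 | (4S,5R)-4-[(1R)-3-methyl-1-(triethylsilyloxy)but-3-en-1-yl]-5-(prop-1-yn-1-yl)oxolan-2-one | C=C(C)C[C@@H](O[Si](CC)(CC)CC)[C@H]1CC(=O)O[C@H]1C#CC | intermediate
8 | (3S,4R)-6-methyl-3-[(aS)-3-methylpenta-1,2,4-trien-1-yl]-4-(triethylsilyloxy)hept-6-enoic acid | C=CC(C)=[C@@]=C([H])[C@H](CC(=O)O)[C@@H](CC(C)=C)O[Si](CC)(CC)CC | intermediate
9 | (3S,4R)-4-hydroxy-6-methyl-3-[(aS)-3-methylpenta-1,2,4-trien-1-yl]hept-6-enoic acid | C=CC(C)=[C@@]=C([H])[C@H](CC(=O)O)[C@H](O)CC(C)=C | intermediate
10 | (4S,5R)-4-[(aS)-3-methylpenta-1,2,4-trien-1-yl]-5-(2-methylprop-2-en-1-yl)oxolan-2-one (cis) | C=CC(C)=[C@@]=C([H])[C@@H]1CC(=O)O[C@@H]1CC(C)=C | intermediate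
11 | (3aS,8aR,9aR)-5,8a-dimethyl-3a,7,8,8a,9,9a-hexahydronaphtho[2,3-b]furan-2(3H)-one (13-noreudesma-3,5-dien-12,8-olide) | O=C1C[C@H]2C=C3C(C)=CCC[C@]3(C)C[C@H]2O1 | intermediate
12 | (3aS,5S,8aR,9aR)-5,8a-dimethyl-3a,5,6,7,8,8a,9,9a-octahydronaphtho[2,3-b]furan-2(3H)-one (13-noralantolactone) | O=C1C[C@H]2C=C3[C@@H](C)CCC[C@]3(C)C[C@H]2O1 | intermediate
13 | 3-[(dimethylamino)methyl] derivative of 12 (mixture at C3) | O=C1C(CN(C)C)[C@H]2C=C3[C@@H](C)CCC[C@]3(C)C[C@H]2O1 | intermediate
14 | 3-[(trimethylammonio)methyl] derivative of 12, iodide | O=C1C(C[N+](C)(C)C)[C@H]2C=C3[C@@H](C)CCC[C@]3(C)C[C@H]2O1.[I-] | intermediate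
15 | (+)-alantolactone, (3aR,5S,8aR,9aR)-5,8a-dimethyl-3-methylidene-3a,5,6,7,8,8a,9,9a-octahydronaphtho[2,3-b]furan-2(3H)-one | O=C1C(=C)[C@H]2C=C3[C@@H](C)CCC[C@]3(C)C[C@H]2O1 | intermediate
16 | (S)-(+)-carvone | CC1=CC[C@@H](CC1=O)C(=C)C | starting material
17 | (5S)-2-methyl-5-(prop-1-en-2-yl)cyclohexan-1-one (mixture at C2) | CC1CC[C@@H](CC1=O)C(=C)C | intermediate
18 | imine of 17 with (S)-1-phenylethylamine | CC1CC[C@@H](CC1=N[C@@H](C)c1ccccc1)C(=C)C | intermediate
19 | imine of 20 with (S)-1-phenylethylamine | COC(=O)CC[C@@]1(C)CC[C@@H](CC1=N[C@@H](C)c1ccccc1)C(=C)C | intermediate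
20 | methyl 3-[(1R,4S)-1-methyl-2-oxo-4-(prop-1-en-2-yl)cyclohexyl]propanoate | COC(=O)CC[C@@]1(C)CC[C@@H](CC1=O)C(=C)C | intermediate
21 | 3-[(1R,4S)-1-methyl-2-oxo-4-(prop-1-en-2-yl)cyclohexyl]propanoic acid | OC(=O)CC[C@@]1(C)CC[C@@H](CC1=O)C(=C)C | intermediate
22 | (2R,5S)-2-ethenyl-2-methyl-5-(prop-1-en-2-yl)cyclohexan-1-one | C=C[C@@]1(C)CC[C@@H](CC1=O)C(=C)C | intermediate
23 | (2R,5S)-2-ethenyl-2-methyl-5-(prop-1-en-2-yl)cyclohexane-1-carbonitrile (mixture at C1) | C=C[C@@]1(C)CC[C@@H](CC1C#N)C(=C)C | intermediate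
24 | lithium ketimide from 23 and methyllithium | C=C[C@@]1(C)CC[C@@H](CC1C(C)=N[Li])C(=C)C | intermediate
25 | 1-[(2R,5S)-2-ethenyl-2-methyl-5-(prop-1-en-2-yl)cyclohexyl]ethan-1-one (mixture at C1) | C=C[C@@]1(C)CC[C@@H](CC1C(C)=O)C(=C)C | intermediate
26 | 1-[(1S,2R,5S)-2-ethenyl-2-methyl-5-(prop-1-en-2-yl)cyclohexyl]ethan-1-one (acetyl trans to vinyl) | C=C[C@@]1(C)CC[C@@H](C[C@@H]1C(C)=O)C(=C)C | intermediate
27 | (1R,2R,4S)-1-ethenyl-1-methyl-2,4-di(prop-1-en-2-yl)cyclohexane (ent-β-elemene) | C=C[C@@]1(C)CC[C@@H](C[C@@H]1C(C)=C)C(=C)C | intermediate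
28 | (1R,2R,4S)-4-(3-chloroprop-1-en-2-yl)-1-ethenyl-1-methyl-2-(prop-1-en-2-yl)cyclohexane | C=C[C@@]1(C)CC[C@@H](C[C@@H]1C(C)=C)C(=C)CCl | intermediate
29 | 2-[(1S,3R,4R)-4-ethenyl-4-methyl-3-(prop-1-en-2-yl)cyclohexyl]prop-2-enal (ent-β-elemenal) | C=C[C@@]1(C)CC[C@@H](C[C@@H]1C(C)=C)C(=C)C=O | intermediate
30 | CNP0175206.1 (spiro oxa-Diels–Alder adduct of 15 and 29) | C=C[C@@]1(C)CC[C@H](C2=CO[C@@]3(CC2)C(=O)O[C@@H]2C[C@@]4(C)CCC[C@H](C)C4=C[C@@H]23)C[C@@H]1C(=C)C | target

## Summary

Total step count: 18. Longest linear sequence: 10 steps (steps 9 to 18, from (S)-carvone); the alantolactone branch is 9 steps (steps 1 to 8, then step 18).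

Three steps most likely to fail:

1. Step 7. What may go wrong: insufficient discrimination between the two trisubstituted double bonds of the conjugated diene, 1,4-addition of hydrogen to give the tetrasubstituted Δ4 isomer, or over-reduction. Fallback: setting out from 11, hydroboration with 9-BBN (THF, 0 to 40 °C), which responds far more strongly to steric hindrance, should add boron to C3 and hydrogen to C4 from the α face. Oxidation with H2O2 at pH 7 then gives (3aS,5R,6R,8aR,9aR)-type 3α-alcohol F1. Acylation with PhOC(S)Cl, pyridine and DMAP in CH2Cl2 gives the phenyl thionocarbonate F2. Barton–McCombie deoxygenation (Bu3SnH, AIBN, toluene, 90 °C) returns to the route at 12.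

2. Step 18. What may go wrong: self-dimerisation or polymerisation of the enal in competition with the cross cycloaddition, and poor facial selectivity at the spiro carbon. Fallback: a stepwise construction of the dihydropyran from 29 and 15. Conjugate addition of iodide to 29 (NaI, Me3SiCl, MeCN, −20 °C) with trapping by ethane-1,2-diol gives the β-iodo dioxolane F3. Its primary radical (Bu3SnH added slowly, AIBN, benzene, 80 °C) adds to the methylene group of 15 in a Giese reaction to give the C11–H lactone F4. Hydroxylation of its lithium enolate (LiN(i-Pr)2, THF, −78 °C, then 2-(phenylsulfonyl)-3-phenyloxaziridine) from the convex face gives the tertiary α-hydroxy lactone F5. Acid (pyridinium p-toluenesulfonate, wet acetone, then toluene at 100 °C with removal of water) cleaves the acetal, closes the lactol and dehydrates it to the enol ether, which comes back to the route at 30.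

3. Step 16. What may go wrong: poor site selectivity between the two isopropenyl groups and chlorination of both. Fallback: the three-carbon unit is oxidised while only one isopropenyl group is present, setting out from nitrile 23. Chlorination (Ca(OCl)2, CO2, CH2Cl2/H2O, 0 °C) gives the allylic chloride F6. KOAc in DMF at 60 °C gives the acetate F7. Excess CH3Li (Et2O, 0 °C to rt), then HCl (1 M) and NaOMe in MeOH, converts the nitrile into the methyl ketone and cleaves the acetate to give the hydroxy ketone F8. Methylenation with excess Ph3PCH3Br and t-BuOK gives ent-β-elemen-13-ol F9. MnO2 in CH2Cl2 oxidises the allylic alcohol and comes back to the route at 29.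

Further compounds
F1 | step 7 | 3α-hydroxy derivative of 12 (6-hydroxy-5,8a-dimethyl-3a,5,6,7,8,8a,9,9a-octahydronaphtho[2,3-b]furan-2(3H)-one, hydroxyl trans to the C4 methyl) | O=C1C[C@H]2C=C3[C@@H](C)[C@H](O)CC[C@]3(C)C[C@H]2O1
F2 | step 7 | O-phenyl thionocarbonate of F1 | O=C1C[C@H]2C=C3[C@@H](C)[C@H](OC(=S)Oc4ccccc4)CC[C@]3(C)C[C@H]2O1
F3 | step 18 | 2-{1-[(1S,3R,4R)-4-ethenyl-4-methyl-3-(prop-1-en-2-yl)cyclohexyl]-2-iodoethyl}-1,3-dioxolane (mixture at the new centre) | ICC(C1OCCO1)[C@H]1CC[C@](C)(C=C)[C@H](C1)C(C)=C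
F4 | step 18 | Giese adduct: 13-noralantolactone carrying at C11 the chain CH2CH2CH(1,3-dioxolan-2-yl)(elemanyl) (mixtures at C11 and the chain centre) | O=C1C(CCC(C2OCCO2)[C@H]2CC[C@](C)(C=C)[C@H](C2)C(C)=C)[C@H]3C=C4[C@@H](C)CCC[C@]4(C)C[C@H]3O1
F5 | step 18 | 11-hydroxy derivative of F4 (hydroxyl on the face of H7 and H8) | O=C1[C@@](O)(CCC(C2OCCO2)[C@H]2CC[C@](C)(C=C)[C@H](C2)C(C)=C)[C@H]3C=C4[C@@H](C)CCC[C@]4(C)C[C@H]3O1
F6 | step 16 | (2R,5S)-5-(3-chloroprop-1-en-2-yl)-2-ethenyl-2-methylcyclohexane-1-carbonitrile (mixture at C1) | C=C[C@@]1(C)CC[C@@H](CC1C#N)C(=C)CCl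
F7 | step 16 | 2-[(1S,4R)-3-cyano-4-ethenyl-4-methylcyclohexyl]prop-2-en-1-yl acetate (mixture at C3) | C=C[C@@]1(C)CC[C@@H](CC1C#N)C(=C)COC(C)=O
F8 | step 16 | 1-[(1S,2R,5S)-2-ethenyl-5-(3-hydroxyprop-1-en-2-yl)-2-methylcyclohexyl]ethan-1-one | C=C[C@@]1(C)CC[C@@H](C[C@@H]1C(C)=O)C(=C)CO
F9 | step 16 | 2-[(1S,3R,4R)-4-ethenyl-4-methyl-3-(prop-1-en-2-yl)cyclohexyl]prop-2-en-1-ol (ent-β-elemen-13-ol) | C=C[C@@]1(C)CC[C@@H](C[C@@H]1C(C)=C)C(=C)CO
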